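**Plan**
- Cuts: first the side-chain Cα=Cβ bond, back to a C6 ester. Then C4a–C5 and C8–C8a together, which removes the whole benzo ring and leaves a trans-5,6-disubstituted 1,4-dioxan-2-one plus methyl coumalate. Last, the lactone C–O bond and the C2–C3 bond (aldol).
- Enabling feature: the benzo ring of the 2,3-dihydro-1,4-benzodioxine bears only O1 (on C8a), O4 (on C4a) and one carbon substituent at C6, para to C8a. A ketene acetal imprints this 4-alkoxybenzoate pattern on coumalate, and the second oxygen rides on the ketene acetal CH.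
- Forward order: guaiacyl ring bought with vanillin → acyclic syn-aldol chain → dioxanone ring by lactonisation → benzo ring by [4+2]/–CO2/–Me3SiOH → acrylic acid chain by Knoevenagel–Doebner condensation.
- Stereochemistry: C2 and C3 are both set in one Evans syn-aldol reaction under (S)-4-benzyloxazolidinone control (syn chain = trans ring). The E alkene arises in the decarboxylative condensation.

Key step: step 10

Remark: the SMILES decodes as (2R,3R), that is trans aryl/CH2OH, with an E acrylic acid. Benzodioxine numbering (O1, C2 aryl, C3 CH2OH, O4, C4a, C5–C8, C8a) is used throughout. TIPS = triisopropylsilyl, TBS = tert-butyldimethylsilyl.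

**Step 1**
Reactants: 1 vanillin
Product: 2 3-methoxy-4-(triisopropylsilyloxy)benzaldehyde
Conditions: TIPSCl, imidazole, DMF, rt
Reagents that add atoms: triisopropylsilyl chloride CC(C)[Si](Cl)(C(C)C)C(C)C
Why: Imidazole-promoted O-silylation of a phenol is routine, and the bulky TIPS ether should outlast boron triflate, borohydride, lithium amide, hot toluene and hot pyridine yet fall to fluoride at the end.

**Step 2**
Reactants: 3 diglycolic anhydride
Product: 4 2-(2-tert-butoxy-2-oxoethoxy)acetic acid
Conditions: t-BuOH (excess), DMAP (0.1 equiv), PhMe, 80 °C; aq. citric acid wash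
Reagents that add atoms: tert-butanol CC(C)(C)O
Why: DMAP-catalysed alcoholysis of a symmetrical cyclic anhydride stops at the half-ester, and the tert-butyl ester is chosen because it later resists both borohydride and attack by a neighbouring alkoxide.

**Step 3**
Reactants: 4 2-(2-tert-butoxy-2-oxoethoxy)acetic acid; 5 (S)-4-benzyl-1,3-oxazolidin-2-one
Product: 7 tert-butyl 2-{2-[(4S)-4-benzyl-2-oxo-1,3-oxazolidin-3-yl]-2-oxoethoxy}acetate, via mixed pivalic anhydride 6 (not isolated)
Conditions: PivCl, Et3N, THF, −20 °C; then LiCl, 5, −20 °C → rt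
Reagents that add atoms: pivaloyl chloride CC(C)(C)C(=O)Cl (its atoms are carried only in intermediate 6)
Why: N-acylation of an oxazolidinone through a mixed pivalic anhydride with LiCl/Et3N activation is routine, and attack occurs at the unhindered alkoxyacetyl carbonyl.

**Step 4**
Reactants: 7 tert-butyl 2-{2-[(4S)-4-benzyl-2-oxo-1,3-oxazolidin-3-yl]-2-oxoethoxy}acetate; 2 3-methoxy-4-(triisopropylsilyloxy)benzaldehyde
Product: 9 tert-butyl 2-{[(2S,3R)-1-[(4S)-4-benzyl-2-oxo-1,3-oxazolidin-3-yl]-3-hydroxy-3-[3-methoxy-4-(triisopropylsilyloxy)phenyl]-1-oxopropan-2-yl]oxy}acetate (syn-aldol adduct), via Z dibutylboron enolate 8 (not isolated)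
Conditions: Bu2BOTf, Et3N, CH2Cl2, −78 → 0 °C; 2, −78 → 0 °C; pH 7 buffer, MeOH, 30% H2O2, 0 °C
Reagents that add atoms: dibutylboron triflate CCCCB(CCCC)OS(=O)(=O)C(F)(F)F (its atoms are carried only in intermediate 8)
Why: In this Evans syn-aldol reaction, soft enolisation touches only the imide and gives Z enolate 8, which adds through a Zimmerman–Traxler chair on the face away from the benzyl group and so sets both stereocentres (future C3 and C2) in the syn relationship that maps onto the trans ring.

**Step 5**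
Reactants: 9 syn-aldol adduct
Product: 10 tert-butyl 2-{[(1R,2R)-1,3-dihydroxy-1-[3-methoxy-4-(triisopropylsilyloxy)phenyl]propan-2-yl]oxy}acetate
Conditions: NaBH4, THF–H2O (4:1), 0 °C → rt
Reagents that add atoms: none
Why: Chemoselective reductive cleavage of the N-acyl oxazolidinone should spare the tert-butyl ester, release the auxiliary for recovery and disturb neither stereocentre (the ether carbon changes from S to R by CIP priorities only).

**Step 6**
Reactants: 10 diol
Product: 11 tert-butyl 2-{[(1R,2R)-3-(tert-butyldimethylsilyloxy)-1-hydroxy-1-[3-methoxy-4-(triisopropylsilyloxy)phenyl]propan-2-yl]oxy}acetate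
Conditions: TBSCl (1.05 equiv), imidazole, CH2Cl2, 0 °C
Reagents that add atoms: tert-butyldimethylsilyl chloride CC(C)(C)[Si](C)(C)Cl
Why: Selective silylation of a primary over a secondary benzylic alcohol on steric grounds is standard and blocks the hydroxyl that would otherwise compete in the lactonisation.

**Step 7**
Reactants: 11 primary TBS ether
Product: 13 2-{[(1R,2R)-3-(tert-butyldimethylsilyloxy)-1-hydroxy-1-[3-methoxy-4-(triisopropylsilyloxy)phenyl]propan-2-yl]oxy}acetic acid, via bis(trimethylsilyl) derivative 12 (not isolated)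
Conditions: TMSOTf, 2,6-lutidine, CH2Cl2, 0 °C → rt; then THF, aq. citric acid (pH 4), 0 °C
Reagents that add atoms: trimethylsilyl triflate C[Si](C)(C)OS(=O)(=O)C(F)(F)F (its atoms are carried only in intermediate 12)
Why: Silyl-triflate-mediated dealkylation of a tert-butyl ester (loss of isobutene) under lutidine buffering avoids the protic acid that would ionise the electron-rich benzylic alcohol, and the labile Me3Si ester and ether of 12 hydrolyse at pH 4 while the TBS and TIPS ethers stay.

**Step 8**
Reactants: 13 hydroxy acid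
Product: 14 (5R,6R)-5-[(tert-butyldimethylsilyloxy)methyl]-6-[3-methoxy-4-(triisopropylsilyloxy)phenyl]-1,4-dioxan-2-one (trans)
Conditions: DCC, DMAP (cat.), CH2Cl2 (0.02 M), 0 °C → rt
Reagents that add atoms: none
Why: Steglich-type carbodiimide lactonisation closes the six-membered ring by acylation of the benzylic oxygen (6-exo-trig), so no C–O bond at a stereocentre is touched and the two substituents end up trans-diequatorial.

**Step 9**
Reactants: 14 trans-dioxanone
Product: 16 (5R,6R)-5-[(tert-butyldimethylsilyloxy)methyl]-6-[3-methoxy-4-(triisopropylsilyloxy)phenyl]-2-(trimethylsilyloxy)-5,6-dihydro-1,4-dioxine, via lithium enolate 15 (not isolated)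
Conditions: LiN(SiMe3)2, TMSCl–Et3N (1:1, centrifuged), THF, −78 → 0 °C; evaporate, pentane, filter under Ar
Reagents that add atoms: trimethylsilyl chloride C[Si](C)(C)Cl; lithium bis(trimethylsilyl)amide [Li]N([Si](C)(C)C)[Si](C)(C)C (lithium is carried only in intermediate 15)
Why: Kinetic deprotonation of the only acidic position (O–CH2–C=O) with in situ O-silylation is the established entry to silyl ketene acetals of 1,4-dioxan-2-ones, as used for Ireland–Claisen rearrangements, and the non-aqueous work-up spares the hydrolytically labile product.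

**Step 10**
Reactants: 16 cyclic silyl ketene acetal; 17 methyl coumalate
Product: 20 methyl (2R,3R)-3-[(tert-butyldimethylsilyloxy)methyl]-2-[3-methoxy-4-(triisopropylsilyloxy)phenyl]-2,3-dihydro-1,4-benzodioxine-6-carboxylate, via bridged lactone cycloadduct 18 (not isolated), via dihydroarene 19 (not isolated)
Conditions: 17 (1.5 equiv), i-Pr2NEt (0.1 equiv), PhMe, silanised sealed tube, 60 °C, then 110 °C; cool, DBU, rt
Reagents that add atoms: none
Why: Proposed new method: the CH carbon C3 of 16, made nucleophilic by the two oxygens on C2 against the single oxygen it carries itself, attacks the doubly activated C6 of pyrone 17 while the acetal carbon C2 bonds to pyrone C3 in a polar, asynchronous inverse-electron-demand [4+2] cycloaddition that gives bridged lactone 18. At 110 °C 18 extrudes CO2 by retro-[4+2] to dihydroarene 19, whose C4a–H is the γ-hydrogen of a dienoate, so DBU removes it and the extended enolate expels Me3SiO− from C8a (E1cB), which aromatises the ring at the correct oxidation level. The closest known reaction types are the benzannulation of methyl coumalate with acyclic ketene acetals to 4-alkoxybenzoates and the catechol annulation of electron-poor 2-pyrones with 1,1,2-trialkoxyethenes; a lactone-derived cyclic silyl ketene acetal has not been shown in this role. The one new ring, the benzo ring, closes by intermolecular [4+2] annulation onto the intact dioxane ring through the bonds C4a–C5 and C8–C8a. No lasting stereocentre is created, since the sp3 centres of 18 and 19 vanish on aromatisation whatever the facial or endo/exo course, and C2–H and C3–H are never acidic or allylic on the way. Two selectivities are needed: regiochemistry, secured by the matched polarity that puts the ester para to C8a–O1, and loss of OSiMe3 in preference to ring oxygen O1, secured by the more stable silanolate leaving group and by the dioxane ring, which holds O1 close to the plane of the enolate while the exocyclic OSiMe3 stands pseudoaxial and overlaps with the π system; holding the mixture at 60 °C until 16 is used up keeps the silanol, which appears only after CO2 loss, away from the ketene acetal.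

**Step 11**
Reactants: 20 benzodioxine ester
Product: 21 {(2R,3R)-3-[(tert-butyldimethylsilyloxy)methyl]-2-[3-methoxy-4-(triisopropylsilyloxy)phenyl]-2,3-dihydro-1,4-benzodioxin-6-yl}methanol
Conditions: i-Bu2AlH (2.5 equiv), CH2Cl2, −78 → −20 °C; aq. potassium sodium tartrate
Reagents that add atoms: none
Why: Hydride reduction of an aromatic methyl ester to the benzylic alcohol with i-Bu2AlH is standard and compatible with silyl ethers and aryl alkyl ethers.

**Step 12**
Reactants: 21 benzylic alcohol
Product: 22 (2R,3R)-3-[(tert-butyldimethylsilyloxy)methyl]-2-[3-methoxy-4-(triisopropylsilyloxy)phenyl]-2,3-dihydro-1,4-benzodioxine-6-carbaldehyde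
Conditions: MnO2 (activated, excess), CH2Cl2, rt
Reagents that add atoms: none
Why: MnO2 oxidation takes benzylic alcohols selectively to aldehydes without over-oxidation and leaves ethers and silyl ethers alone.

**Step 13**
Reactants: 22 aldehyde
Product: 24 (E)-3-{(2R,3R)-3-[(tert-butyldimethylsilyloxy)methyl]-2-[3-methoxy-4-(triisopropylsilyloxy)phenyl]-2,3-dihydro-1,4-benzodioxin-6-yl}prop-2-enoic acid, via arylidenemalonic acid 23 (not isolated)
Conditions: malonic acid, piperidine (0.2 equiv), pyridine, 80 °C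
Reagents that add atoms: malonic acid O=C(O)CC(=O)O
Why: In this Knoevenagel–Doebner condensation, diacid 23 decarboxylates in hot pyridine to the thermodynamically preferred E-cinnamic acid, and no base-sensitive free para-hydroxybenzyl ether is present at this stage.

**Step 14**
Reactants: 24 bis-silylated acid
Product: 25 (E)-3-[(2R,3R)-2-(4-hydroxy-3-methoxyphenyl)-3-(hydroxymethyl)-2,3-dihydro-1,4-benzodioxin-6-yl]prop-2-enoic acid (target)
Conditions: n-Bu4NF, AcOH (1:1), THF, 0 °C → rt; aq. citric acid work-up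
Reagents that add atoms: none
Why: Fluoride-induced desilylation removes both silyl ethers, and the acetic acid buffer prevents a free phenoxide from opening the C2–O1 bond through a quinone methide and eroding the C2 configuration.

**Compound list**
1 | vanillin | COc1cc(C=O)ccc1O | starting material
2 | 3-methoxy-4-(triisopropylsilyloxy)benzaldehyde | COc1cc(C=O)ccc1O[Si](C(C)C)(C(C)C)C(C)C | intermediate
3 | diglycolic anhydride | O=C1COCC(=O)O1 | starting material
4 | 2-(2-tert-butoxy-2-oxoethoxy)acetic acid | CC(C)(C)OC(=O)COCC(=O)O | intermediate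
5 | (S)-4-benzyl-1,3-oxazolidin-2-one | O=C1N[C@@H](Cc2ccccc2)CO1 | starting material
6 | mixed anhydride of 4 and pivalic acid | CC(C)(C)OC(=O)COCC(=O)OC(=O)C(C)(C)C | intermediate
7 | tert-butyl 2-{2-[(4S)-4-benzyl-2-oxo-1,3-oxazolidin-3-yl]-2-oxoethoxy}acetate | CC(C)(C)OC(=O)COCC(=O)N1[C@@H](Cc2ccccc2)COC1=O | intermediate
8 | Z dibutylboron enolate of 7 | CCCCB(CCCC)O/C(=C\OCC(=O)OC(C)(C)C)N1[C@@H](Cc2ccccc2)COC1=O | intermediate
9 | (2S,3R) syn-aldol adduct | CC(C)(C)OC(=O)CO[C@@H]([C@H](O)c1ccc(O[Si](C(C)C)(C(C)C)C(C)C)c(OC)c1)C(=O)N1[C@@H](Cc2ccccc2)COC1=O | intermediate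
10 | (1R,2R) 1,3-diol tert-butyl ester | CC(C)(C)OC(=O)CO[C@@H]([C@H](O)c1ccc(O[Si](C(C)C)(C(C)C)C(C)C)c(OC)c1)CO | intermediate
11 | (1R,2R) primary TBS ether, tert-butyl ester | CC(C)(C)OC(=O)CO[C@@H]([C@H](O)c1ccc(O[Si](C(C)C)(C(C)C)C(C)C)c(OC)c1)CO[Si](C)(C)C(C)(C)C | intermediate
12 | trimethylsilyl ester and benzylic trimethylsilyl ether of 13 | C[Si](C)(C)OC(=O)CO[C@@H]([C@H](O[Si](C)(C)C)c1ccc(O[Si](C(C)C)(C(C)C)C(C)C)c(OC)c1)CO[Si](C)(C)C(C)(C)C | intermediate
13 | (1R,2R) hydroxy acid | OC(=O)CO[C@@H]([C@H](O)c1ccc(O[Si](C(C)C)(C(C)C)C(C)C)c(OC)c1)CO[Si](C)(C)C(C)(C)C | intermediate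
14 | (5R,6R)-trans-1,4-dioxan-2-one | COc1cc([C@H]2OC(=O)CO[C@@H]2CO[Si](C)(C)C(C)(C)C)ccc1O[Si](C(C)C)(C(C)C)C(C)C | intermediate
15 | lithium enolate of 14 | COc1cc([C@H]2OC(O[Li])=CO[C@@H]2CO[Si](C)(C)C(C)(C)C)ccc1O[Si](C(C)C)(C(C)C)C(C)C | intermediate
16 | (5R,6R)-2-(trimethylsilyloxy)-5,6-dihydro-1,4-dioxine (silyl ketene acetal) | COc1cc([C@H]2OC(O[Si](C)(C)C)=CO[C@@H]2CO[Si](C)(C)C(C)(C)C)ccc1O[Si](C(C)C)(C(C)C)C(C)C | intermediate
17 | methyl coumalate | COC(=O)C1=COC(=O)C=C1 | starting material
18 | dioxane-fused 2-oxabicyclo[2.2.2]oct-5-en-3-one cycloadduct (transient centres undefined) | COc1cc([C@H]2OC3(O[Si](C)(C)C)C4C=C(C(=O)OC)C(OC4=O)C3O[C@@H]2CO[Si](C)(C)C(C)(C)C)ccc1O[Si](C(C)C)(C(C)C)C(C)C | intermediate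
19 | methyl (2R,3R)-8a-(trimethylsilyloxy)-2,3,4a,8a-tetrahydro-1,4-benzodioxine-6-carboxylate derivative (C4a, C8a undefined) | COc1cc([C@H]2OC3(O[Si](C)(C)C)C=CC(C(=O)OC)=CC3O[C@@H]2CO[Si](C)(C)C(C)(C)C)ccc1O[Si](C(C)C)(C(C)C)C(C)C | intermediate
20 | methyl (2R,3R)-benzodioxine-6-carboxylate, TBS/TIPS protected | COc1cc([C@H]2Oc3ccc(C(=O)OC)cc3O[C@@H]2CO[Si](C)(C)C(C)(C)C)ccc1O[Si](C(C)C)(C(C)C)C(C)C | intermediate
21 | (2R,3R) C6 benzylic alcohol | COc1cc([C@H]2Oc3ccc(CO)cc3O[C@@H]2CO[Si](C)(C)C(C)(C)C)ccc1O[Si](C(C)C)(C(C)C)C(C)C | intermediate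
22 | (2R,3R) C6 aldehyde | COc1cc([C@H]2Oc3ccc(C=O)cc3O[C@@H]2CO[Si](C)(C)C(C)(C)C)ccc1O[Si](C(C)C)(C(C)C)C(C)C | intermediate
23 | (2R,3R) arylidenemalonic acid | COc1cc([C@H]2Oc3ccc(C=C(C(=O)O)C(=O)O)cc3O[C@@H]2CO[Si](C)(C)C(C)(C)C)ccc1O[Si](C(C)C)(C(C)C)C(C)C | intermediate
24 | (2R,3R,E) bis-silylated acrylic acid | COc1cc([C@H]2Oc3ccc(/C=C/C(=O)O)cc3O[C@@H]2CO[Si](C)(C)C(C)(C)C)ccc1O[Si](C(C)C)(C(C)C)C(C)C | intermediate
25 | (E)-3-[(2R,3R)-2-(4-hydroxy-3-methoxyphenyl)-3-(hydroxymethyl)-2,3-dihydro-1,4-benzodioxin-6-yl]prop-2-enoic acid | COc1cc([C@H]2Oc3ccc(/C=C/C(=O)O)cc3O[C@@H]2CO)ccc1O | target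

Total step count: 14. Longest linear sequence: 13 steps (3 → 25, steps 2–14); step 1 is a one-step side branch.

**Steps most likely to fail**

1. Step 10 (new method).
   - What may go wrong: the polar addition may stop after the first C–C bond, with silyl transfer to the pyrone-derived dienolate in place of ring closure. The ketene acetal may be protodesilylated by silanol that is released too early. Aromatisation may proceed by departure of ring oxygen O1, which opens the ring, in place of silanolate.
   - Fallback, known chemistry only: the arene is bought, O4–C4a is made by Williamson alkylation and O1–C8a by SNAr. It sets out from auxiliary 5 and aldehyde 2 and returns at 20.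
   - Commercial methyl 4-fluoro-3-hydroxybenzoate is alkylated with tert-butyl bromoacetate (K2CO3, DMF) to methyl 3-(2-tert-butoxy-2-oxoethoxy)-4-fluorobenzoate F1.
   - CF3CO2H gives the aryloxyacetic acid F2.
   - PivCl/Et3N gives its mixed pivalic anhydride F3, which acylates 5 (LiCl) to the aryloxyacetyl imide F4.
   - Bu2BOTf/Et3N forms the Z boron enolate F5, which adds to 2 in the same Evans syn sense to give the aldol adduct F6.
   - NaBH4 in aqueous THF gives the diol F7, and TBSCl/imidazole gives the primary silyl ether F8.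
   - NaH in DMF then closes the ring by intramolecular SNAr of the benzylic alkoxide on the fluoride para to the ester, with retention at C2, to give 20.

2. Step 9.
   - What may go wrong: competing C-silylation, Claisen self-condensation of the lactone enolate, and hydrolysis of the trimethylsilyl ketene acetal during isolation or transfer.
   - Fallback, another activating group made by another route: it sets out from 14 and returns at 20.
   - Lactone 14 is thionated (Lawesson's reagent, PhMe, 90 °C) to the thionolactone F9.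
   - LiN(SiMe3)2 at −78 °C gives the lithium enethiolate F10, which MeI alkylates on sulfur to the chromatography-stable ketene O,S-acetal F11.
   - Heating F11 with 17 should lead through the bridged lactone F12 and, after loss of CO2, the dihydroarene F13.
   - Methanethiol, a far better leaving group than the ring alkoxide, departs from F13 to give 20.
   - The cycloaddition stays of the same unproven type, but the handling problem of the dienophile is removed.

3. Step 7.
   - What may go wrong: ionisation at the electron-rich benzylic carbon under silyl triflate, with epimerisation at the future C2 or elimination to an enol ether, and exchange or loss of the primary silyl ether.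
   - Fallback, redox in place of dealkylation and carbodiimide closure: it sets out from 11, returns at 14 and bypasses 13 and step 8.
   - i-Bu2AlH (CH2Cl2, −78 → 0 °C) reduces the tert-butyl ester to the 2-hydroxyethyl ether diol F14.
   - TEMPO (cat.)/PhI(OAc)2 oxidises the primary alcohol selectively.
   - The aldehyde stage closes on the benzylic hydroxyl to the lactol F15, which the same reagent oxidises on to lactone 14 (oxidative lactonisation of a 1,5-diol).

**Further compounds**
F1 | step 10 | methyl 3-(2-tert-butoxy-2-oxoethoxy)-4-fluorobenzoate | COC(=O)c1ccc(F)c(OCC(=O)OC(C)(C)C)c1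
F2 | step 10 | 2-[2-fluoro-5-(methoxycarbonyl)phenoxy]acetic acid | COC(=O)c1ccc(F)c(OCC(=O)O)c1
F3 | step 10 | mixed anhydride of F2 and pivalic acid | COC(=O)c1ccc(F)c(OCC(=O)OC(=O)C(C)(C)C)c1
F4 | step 10 | methyl 3-{2-[(4S)-4-benzyl-2-oxo-1,3-oxazolidin-3-yl]-2-oxoethoxy}-4-fluorobenzoate | COC(=O)c1ccc(F)c(OCC(=O)N2[C@@H](Cc3ccccc3)COC2=O)c1
F5 | step 10 | Z dibutylboron enolate of F4 | CCCCB(CCCC)O/C(=C\Oc1cc(C(=O)OC)ccc1F)N1[C@@H](Cc2ccccc2)COC1=O
F6 | step 10 | (2S,3R) syn-aldol adduct of F4 and 2 | COC(=O)c1ccc(F)c(O[C@@H]([C@H](O)c2ccc(O[Si](C(C)C)(C(C)C)C(C)C)c(OC)c2)C(=O)N2[C@@H](Cc3ccccc3)COC2=O)c1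
F7 | step 10 | methyl 3-{[(1R,2R)-1,3-dihydroxy-1-[3-methoxy-4-(triisopropylsilyloxy)phenyl]propan-2-yl]oxy}-4-fluorobenzoate | COC(=O)c1ccc(F)c(O[C@@H]([C@H](O)c2ccc(O[Si](C(C)C)(C(C)C)C(C)C)c(OC)c2)CO)c1
F8 | step 10 | primary TBS ether of F7 | COC(=O)c1ccc(F)c(O[C@@H]([C@H](O)c2ccc(O[Si](C(C)C)(C(C)C)C(C)C)c(OC)c2)CO[Si](C)(C)C(C)(C)C)c1
F9 | step 9 | (5R,6R)-5-[(tert-butyldimethylsilyloxy)methyl]-6-[3-methoxy-4-(triisopropylsilyloxy)phenyl]-1,4-dioxane-2-thione | COc1cc([C@H]2OC(=S)CO[C@@H]2CO[Si](C)(C)C(C)(C)C)ccc1O[Si](C(C)C)(C(C)C)C(C)C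
F10 | step 9 | lithium enethiolate of F9 | COc1cc([C@H]2OC(S[Li])=CO[C@@H]2CO[Si](C)(C)C(C)(C)C)ccc1O[Si](C(C)C)(C(C)C)C(C)C
F11 | step 9 | (5R,6R)-2-(methylsulfanyl)-5,6-dihydro-1,4-dioxine analogue of 16 | COc1cc([C@H]2OC(SC)=CO[C@@H]2CO[Si](C)(C)C(C)(C)C)ccc1O[Si](C(C)C)(C(C)C)C(C)C
F12 | step 9 | methylsulfanyl analogue of bridged lactone 18 | COc1cc([C@H]2OC3(SC)C4C=C(C(=O)OC)C(OC4=O)C3O[C@@H]2CO[Si](C)(C)C(C)(C)C)ccc1O[Si](C(C)C)(C(C)C)C(C)C
F13 | step 9 | methylsulfanyl analogue of dihydroarene 19 | COc1cc([C@H]2OC3(SC)C=CC(C(=O)OC)=CC3O[C@@H]2CO[Si](C)(C)C(C)(C)C)ccc1O[Si](C(C)C)(C(C)C)C(C)C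
F14 | step 7 | (1R,2R)-3-(tert-butyldimethylsilyloxy)-2-(2-hydroxyethoxy)-1-[3-methoxy-4-(triisopropylsilyloxy)phenyl]propan-1-ol | OCCO[C@@H]([C@H](O)c1ccc(O[Si](C(C)C)(C(C)C)C(C)C)c(OC)c1)CO[Si](C)(C)C(C)(C)C
F15 | step 7 | (5R,6R)-5-[(tert-butyldimethylsilyloxy)methyl]-6-[3-methoxy-4-(triisopropylsilyloxy)phenyl]-1,4-dioxan-2-ol (lactol, anomers) | COc1cc([C@H]2OC(O)CO[C@@H]2CO[Si](C)(C)C(C)(C)C)ccc1O[Si](C(C)C)(C(C)C)C(C)C
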